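The numbers in the tables are simulated with constants of no real substance; scatter was added.

Keep the 0.30 M flask running past the moment its charge has passed into reaction, and sample from then on.

| flask | solid substrate | remark | time |
|---|---|---|---|
| north-west | 0.60 M | run made earlier |  |
| flask | 0.30 M |  | 15 d |

north-west run (percent of the solid substrate charged)

| time / h | isomer of the product A / % | target / % | solid substrate / % |
|---|---|---|---|
| 3.00 | 0 | 0 | 99.9 |
| 4.00 | 0 | 0 | 97.0 |
| 6.00 | 0.3 | 1.6 | 95.7 |
| 10.0 | 0 | 0.4 | 94.7 |
| 15.0 | 0.2 | 0 | 93.2 |
| 25.0 | 4.8 | 1.0 | 86.7 |
| 40.0 | 10.1 | 1.6 | 80.6 |

(each reading ± 1 percentage point)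

- solid, in amounts per volume of the solution: solid substrate
- steps thought possible: starting material -> intermediate; intermediate <-> target; intermediate <-> isomer of the product A; intermediate -> decomposed reagent; solid substrate <-> starting material; target <-> isomer of the product B
- at the start none of the solid substrate is in solution

- when, up to 15 d, the flask holds most isomer of the product A
- the amount of isomer of the product A, in percent of the solid substrate charged, at that time

In the north-west run, [solid substrate] falls from 95.7% at 6.00 h to 80.6% at 40.0 h, each reading scattering by 1 percentage point. On its 0.60 M charge that reads as 0.00266 M h⁻¹. While solid stands, this reckoning takes that as a steady, zero-order feed, the same in moles at half the charge. Dividing the new charge by it gives 4.69 d: the reckoned run-out time, charge over feed, an estimate of the crossing at which the charge stops feeding the reaction. Isomer of the product A trails that feed in the north-west run, reading 0.2% at 15.0 h and 4.8% at 25.0 h. So the peak is expected some way after the crossing, and the flask stays on.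

The forecast gives 62% at 5 d, saying “the solid is gone at about 95–100 h”; the two reckonings differ, this one standing at 113 h.

The flask gives 76.3% at 6.22 d.

    starting material → intermediate (k = 0.00230 min⁻¹)
    intermediate ⇌ target (K = 1.20, k = 0.00710 min⁻¹)
    intermediate ⇌ isomer of the product A (K = 37.0, k = 0.00310 min⁻¹)
    intermediate → decomposed reagent (k = 5.10 × 10⁻⁴ min⁻¹)
    solid substrate ⇌ starting material, rate k5*(cs5 - [starting material]) while solid is left; crystals form when [starting material] > cs5 (solubility = 0.100 M, k = 6.10 × 10⁻⁴ min⁻¹)
    target ⇌ isomer of the product B (K = 0.460, k = 0.00280 min⁻¹)

At that peak the flask holds 0% solid substrate and 0.0104% starting material, and the peak stands 1.51 d after the reckoned run-out time. The neighbouring flask is the same charge read at 4.0 d, earlier than the run-out time. Charge over feed leaves 14.7% of the charge unreacted there. That neighbour holds 13%, solid or dissolved, of which 5.97% is solid substrate.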